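**Strategy.** The oxane ring is disconnected at its O–C1 bond, back to a linear 1,7-diarylheptane-3,5-diol. The route exploits that C1 is the benzylic carbon para to the free phenolic OH of the guaiacyl ring (ring A), while the C5 hydroxyl is placed for six-membered closure. Two-electron oxidation turns ring A into a para-quinone methide and O5 adds to C1, which forms the ring, the O–C1 bond and the C1 stereocentre in one operation. The precursor carries the 3,5-syn-5,6-syn triol array, made by chelation-controlled aldol addition and syn reduction, with O6 and the ring B phenol as benzyl ethers so that only ring A can be oxidised.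

Key step: step 10

Assumption: carbons are numbered C1–C7 along the heptane chain from ring A (guaiacyl) to ring B (4-oxyphenyl); the tyrosine building block is bought as O-benzyl-L-tyrosine, which spares a separate phenol benzylation and avoids ring nitrosation during diazotisation.

**Route**

Step 1
Reactants: 1 O-benzyl-L-tyrosine
Product: 4 (S)-3-[4-(benzyloxy)phenyl]-2-hydroxypropanoic acid, via diazonium carboxylate 2 (not isolated), via α-lactone 3 (not isolated)
Conditions: NaNO2, 1 M H2SO4, 1,4-dioxane/H2O, 0 °C → rt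
Reagents that add atoms: water (O)
Why: Diazotisation of the α-amino acid (deaminative hydroxylation) should go with overall retention, because the neighbouring carboxylate displaces N2 with inversion to give α-lactone 3 and water opens it at the α-carbon with a second inversion, so the future C6 keeps the (S) configuration.

Step 2
Reactants: 4 (S)-3-[4-(benzyloxy)phenyl]-2-hydroxypropanoic acid
Product: 5 methyl (S)-3-[4-(benzyloxy)phenyl]-2-hydroxypropanoate
Conditions: MeOH, H2SO4 (cat.), 40 °C
Reagents that add atoms: methanol (CO)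
Why: Fischer esterification under acid catalysis should be clean, since no base is present to enolise the stereocentre and the aryl benzyl ether tolerates catalytic acid in methanol.

Step 3
Reactants: 5 methyl (S)-3-[4-(benzyloxy)phenyl]-2-hydroxypropanoate
Product: 6 methyl (S)-2-(benzyloxy)-3-[4-(benzyloxy)phenyl]propanoate
Conditions: BnBr, Ag2O, CH2Cl2, rt, dark
Reagents that add atoms: benzyl bromide (BrCc1ccccc1)
Why: Ag2O-mediated Williamson etherification (Purdie conditions) benzylates the secondary alcohol without a strong base, so the α-stereocentre of the ester should not epimerise.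

Step 4
Reactants: 6 methyl (S)-2-(benzyloxy)-3-[4-(benzyloxy)phenyl]propanoate
Product: 8 (S)-2-(benzyloxy)-3-[4-(benzyloxy)phenyl]propanal, via aluminium hemiacetal 7 (not isolated)
Conditions: i-Bu2AlH (1.1 equiv), CH2Cl2, −78 °C; MeOH, then aq. potassium sodium tartrate
Reagents that add atoms: none
Why: Partial reduction of the α-alkoxy ester at −78 °C should stop at the aldehyde because the tetrahedral aluminium hemiacetal 7, held by the α-benzyloxy oxygen, collapses only on quench; the stereocentre is untouched and the aldehyde is used crude at once.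

Step 5
Reactants: 9 zingerone
Product: 10 4-[4-(tert-butyldimethylsilyloxy)-3-methoxyphenyl]butan-2-one
Conditions: TBSCl, imidazole, DMF, rt
Reagents that add atoms: tert-butyldimethylsilyl chloride (CC(C)(C)[Si](C)(C)Cl)
Why: Imidazole-promoted silylation of the phenol (Corey conditions) masks the acidic OH before the enolate and Lewis acid steps; no stereocentre is involved.

Step 6
Reactants: 10 4-[4-(tert-butyldimethylsilyloxy)-3-methoxyphenyl]butan-2-one
Product: 12 tert-butyl{2-methoxy-4-[3-(trimethylsilyloxy)but-3-en-1-yl]phenoxy}dimethylsilane, via lithium enolate 11 (not isolated)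
Conditions: LiN(i-Pr)2, THF, −78 °C; Me3SiCl, −78 → 0 °C
Reagents that add atoms: chlorotrimethylsilane (C[Si](C)(C)Cl)
Why: Kinetic deprotonation by the hindered amide base at −78 °C should remove a proton from the less substituted methyl group, and O-silylation of lithium enolate 11 traps the terminal silyl enol ether.

Step 7
Reactants: 8 (S)-2-(benzyloxy)-3-[4-(benzyloxy)phenyl]propanal; 12 tert-butyl{2-methoxy-4-[3-(trimethylsilyloxy)but-3-en-1-yl]phenoxy}dimethylsilane
Product: 14 (5S,6S)-6-(benzyloxy)-7-[4-(benzyloxy)phenyl]-1-[4-(tert-butyldimethylsilyloxy)-3-methoxyphenyl]-5-hydroxyheptan-3-one, via magnesium aldolate 13 (not isolated)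
Conditions: MgBr2·OEt2 (3 equiv), CH2Cl2, −78 → −20 °C; 1 M HCl
Reagents that add atoms: none
Why: In this chelation-controlled Mukaiyama aldol addition MgBr2 binds the aldehyde oxygen and the α-benzyloxy oxygen of 8 in a five-membered chelate and the enol silane attacks the face opposite the C7 arylmethyl group (Cram chelate model), which should set C5 as (S), syn to the C6 benzyloxy group.

Step 8
Reactants: 14 (5S,6S)-6-(benzyloxy)-7-[4-(benzyloxy)phenyl]-1-[4-(tert-butyldimethylsilyloxy)-3-methoxyphenyl]-5-hydroxyheptan-3-one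
Product: 16 (3S,5S,6S)-6-(benzyloxy)-7-[4-(benzyloxy)phenyl]-1-[4-(tert-butyldimethylsilyloxy)-3-methoxyphenyl]heptane-3,5-diol, via diethylboron chelate 15 (not isolated)
Conditions: Et2BOMe, THF/MeOH (4:1), −78 °C; NaBH4; AcOH, then MeOH co-evaporation
Reagents that add atoms: none
Why: In this Narasaka–Prasad reduction Et2BOMe ties the C5 hydroxyl and the C3 ketone into the six-membered chelate 15 and NaBH4 delivers hydride externally along the axial trajectory, which should set C3 as (S), 1,3-syn to C5.

Step 9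
Reactants: 16 (3S,5S,6S)-6-(benzyloxy)-7-[4-(benzyloxy)phenyl]-1-[4-(tert-butyldimethylsilyloxy)-3-methoxyphenyl]heptane-3,5-diol
Product: 17 (3S,5S,6S)-6-(benzyloxy)-7-[4-(benzyloxy)phenyl]-1-(4-hydroxy-3-methoxyphenyl)heptane-3,5-diol
Conditions: Bu4NF, AcOH, THF, 0 °C
Reagents that add atoms: none
Why: Fluoride-induced cleavage of the aryl silyl ether, driven by the strong Si–F bond and buffered with acetic acid, should free the ring A phenol and leave the benzyl ethers and the diol untouched.

Step 10
Reactants: 17 (3S,5S,6S)-6-(benzyloxy)-7-[4-(benzyloxy)phenyl]-1-(4-hydroxy-3-methoxyphenyl)heptane-3,5-diol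
Product: 19 rhoiptelol B 6,4''-di-O-benzyl ether, via para-quinone methide 18 (not isolated)
Conditions: DDQ (1.0 equiv), CH2Cl2, 0 °C → rt
Reagents that add atoms: none
Why: DDQ forms a charge-transfer complex with the electron-rich free phenol of ring A and removes hydride from the benzylic C1–H (with loss of the phenolic proton) to give para-quinone methide 18, whose exocyclic carbon C1 is then attacked by the C5 hydroxyl in an oxa-1,6-conjugate addition that restores the aromatic ring. The closest known reaction type is the DDQ or Ag2O oxidation of 4-alkylphenols to para-quinone methides that are captured by an internal or external alcohol. The oxane closes in a 6-exo-trig mode through a chair with the C5 side chain equatorial and the C3 hydroxyl axial. The new C1 stereocentre is controlled by the existing C5 and C3 centres: the aryl group takes the equatorial position, cis to the C5 substituent (1R), and because the para-hydroxybenzylic ether can reopen to 18 in the presence of the mildly acidic hydroquinone by-product, this diequatorial isomer should also be the thermodynamic outcome. The step needs chemoselectivity for ring A and regioselectivity for O5: ring B and O6 are benzyl ethers and can neither form a quinone methide nor add, O3 could only close a strained oxetane, and one equivalent of oxidant at low temperature limits a second oxidation of the product.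

Step 11
Reactants: 19 rhoiptelol B 6,4''-di-O-benzyl ether
Product: 20 rhoiptelol B
Conditions: H2 (1 atm), 10% Pd/C, EtOAc, rt
Reagents that add atoms: none
Why: Heterogeneous hydrogenolysis over Pd/C should cleave both O-benzyl bonds, which are unhindered primary benzylic C–O bonds, faster in neutral ethyl acetate than the hindered ring C1–O bond, and no stereocentre is affected.

**Compound list**

1 | O-benzyl-L-tyrosine, (S)-2-amino-3-[4-(benzyloxy)phenyl]propanoic acid | N[C@@H](Cc1ccc(OCc2ccccc2)cc1)C(=O)O | starting material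
2 | diazonium carboxylate, (S)-3-[4-(benzyloxy)phenyl]-2-diazoniopropanoate | N#[N+][C@@H](Cc1ccc(OCc2ccccc2)cc1)C(=O)[O-] | intermediate
3 | α-lactone, (R)-3-[4-(benzyloxy)benzyl]oxiran-2-one | O1[C@H](Cc2ccc(OCc3ccccc3)cc2)C1=O | intermediate
4 | (S)-3-[4-(benzyloxy)phenyl]-2-hydroxypropanoic acid | O[C@@H](Cc1ccc(OCc2ccccc2)cc1)C(=O)O | intermediate
5 | methyl (S)-3-[4-(benzyloxy)phenyl]-2-hydroxypropanoate | O[C@@H](Cc1ccc(OCc2ccccc2)cc1)C(=O)OC | intermediate
6 | methyl (S)-2-(benzyloxy)-3-[4-(benzyloxy)phenyl]propanoate | O(Cc1ccccc1)[C@@H](Cc1ccc(OCc2ccccc2)cc1)C(=O)OC | intermediate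
7 | aluminium hemiacetal, O-diisobutylaluminium methyl hemiacetal of 8 (hemiacetal carbon unassigned) | O(Cc1ccccc1)[C@@H](Cc1ccc(OCc2ccccc2)cc1)C(OC)O[Al](CC(C)C)CC(C)C | intermediate
8 | (S)-2-(benzyloxy)-3-[4-(benzyloxy)phenyl]propanal | O(Cc1ccccc1)[C@@H](Cc1ccc(OCc2ccccc2)cc1)C=O | intermediate
9 | zingerone, 4-(4-hydroxy-3-methoxyphenyl)butan-2-one | COc1cc(CCC(C)=O)ccc1O | starting material
10 | 4-[4-(tert-butyldimethylsilyloxy)-3-methoxyphenyl]butan-2-one | COc1cc(CCC(C)=O)ccc1O[Si](C)(C)C(C)(C)C | intermediate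
11 | lithium enolate, lithium 4-[4-(tert-butyldimethylsilyloxy)-3-methoxyphenyl]but-1-en-2-olate | [Li+].[O-]C(=C)CCc1ccc(O[Si](C)(C)C(C)(C)C)c(OC)c1 | intermediate
12 | tert-butyl{2-methoxy-4-[3-(trimethylsilyloxy)but-3-en-1-yl]phenoxy}dimethylsilane | C=C(O[Si](C)(C)C)CCc1ccc(O[Si](C)(C)C(C)(C)C)c(OC)c1 | intermediate
13 | magnesium aldolate, O5-bromomagnesium alkoxide of 14 | COc1cc(CCC(=O)C[C@H](O[Mg]Br)[C@@H](OCc2ccccc2)Cc2ccc(OCc3ccccc3)cc2)ccc1O[Si](C)(C)C(C)(C)C | intermediate
14 | (5S,6S)-6-(benzyloxy)-7-[4-(benzyloxy)phenyl]-1-[4-(tert-butyldimethylsilyloxy)-3-methoxyphenyl]-5-hydroxyheptan-3-one | COc1cc(CCC(=O)C[C@H](O)[C@@H](OCc2ccccc2)Cc2ccc(OCc3ccccc3)cc2)ccc1O[Si](C)(C)C(C)(C)C | intermediate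
15 | diethylboron chelate, O5-diethylboryl derivative of 14 | COc1cc(CCC(=O)C[C@H](OB(CC)CC)[C@@H](OCc2ccccc2)Cc2ccc(OCc3ccccc3)cc2)ccc1O[Si](C)(C)C(C)(C)C | intermediate
16 | (3S,5S,6S)-6-(benzyloxy)-7-[4-(benzyloxy)phenyl]-1-[4-(tert-butyldimethylsilyloxy)-3-methoxyphenyl]heptane-3,5-diol | COc1cc(CC[C@H](O)C[C@H](O)[C@@H](OCc2ccccc2)Cc2ccc(OCc3ccccc3)cc2)ccc1O[Si](C)(C)C(C)(C)C | intermediate
17 | (3S,5S,6S)-6-(benzyloxy)-7-[4-(benzyloxy)phenyl]-1-(4-hydroxy-3-methoxyphenyl)heptane-3,5-diol (3,5-syn, 5,6-syn; free guaiacol) | COc1cc(CC[C@H](O)C[C@H](O)[C@@H](OCc2ccccc2)Cc2ccc(OCc3ccccc3)cc2)ccc1O | intermediate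
18 | para-quinone methide, 4-[(3S,5S,6S)-6-(benzyloxy)-7-(4-benzyloxyphenyl)-3,5-dihydroxyheptylidene]-2-methoxycyclohexa-2,5-dien-1-one | COC1=CC(=CC[C@H](O)C[C@H](O)[C@@H](OCc2ccccc2)Cc2ccc(OCc3ccccc3)cc2)C=CC1=O | intermediate
19 | rhoiptelol B 6,4''-di-O-benzyl ether, (1R,3S,5S,6S)-6-(benzyloxy)-7-[4-(benzyloxy)phenyl]-1,5-epoxy-1-(4-hydroxy-3-methoxyphenyl)heptan-3-ol (2,6-cis oxane, axial 4-OH) | COc1cc([C@H]2C[C@H](O)C[C@@H]([C@@H](OCc3ccccc3)Cc3ccc(OCc4ccccc4)cc3)O2)ccc1O | intermediate
20 | rhoiptelol B, (1R,3S,5S,6S)-1,5-epoxy-1-(4-hydroxy-3-methoxyphenyl)-7-(4-hydroxyphenyl)heptane-3,6-diol | COc1cc([C@H]2C[C@H](O)C[C@@H]([C@@H](O)Cc3ccc(O)cc3)O2)ccc1O | target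

**Step count and risk**

Total step count: 11. Longest linear sequence: 9 steps (steps 1–4 and 7–11, from O-benzyl-L-tyrosine).

Steps most likely to fail:

1. Step 10. The cyclised phenol still has a benzylic C1–H and may be oxidised a second time. The quinone methide may also tautomerise to the C1=C2 styrene or be captured intermolecularly, and equilibration at C1 may be incomplete. The fallback sets out from aldehyde 8 and returns at 19, closing the oxane by oxa-Michael addition instead of oxidation. Commercial dehydrozingerone is silylated (TBSCl, imidazole, DMF) to (E)-4-[4-(tert-butyldimethylsilyloxy)-3-methoxyphenyl]but-3-en-2-one F1. This is converted with LiN(i-Pr)2 and Me3SiCl (THF, −78 °C) into tert-butyl{2-methoxy-4-[(1E)-3-(trimethylsilyloxy)buta-1,3-dien-1-yl]phenoxy}dimethylsilane F2. MgBr2·OEt2-mediated Mukaiyama aldol addition of F2 to 8, under the same chelate control as in step 7, should give (1E,5S,6S)-6-(benzyloxy)-7-[4-(benzyloxy)phenyl]-1-[4-(tert-butyldimethylsilyloxy)-3-methoxyphenyl]-5-hydroxyhept-1-en-3-one F3. A sulfonic acid resin (Amberlyst-15, CH2Cl2, rt) then promotes reversible 6-endo-trig addition of O5 to C1, which should settle at the 2,6-cis ketone (1R,5S,6S)-6-(benzyloxy)-7-[4-(benzyloxy)phenyl]-1-[4-(tert-butyldimethylsilyloxy)-3-methoxyphenyl]-1,5-epoxyheptan-3-one F4. LiBH(s-Bu)3 (THF, −78 °C) attacks the ketone from the equatorial side and should give the axial alcohol, the ring A tert-butyldimethylsilyl ether of rhoiptelol B 6,4''-di-O-benzyl ether F5. Bu4NF/AcOH then removes the silyl group to deliver 19.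

2. Step 11. The 2-aryl oxane is itself an electron-rich benzylic ether, so the ring C1–O bond may be hydrogenolysed alongside the benzyl ethers, which would reopen the ring. The fallback sets out from 17 and returns at 20, reversing the order of the last two operations. Hydrogenolysis of 17 (H2, Pd/C, EtOAc/MeOH), which has no benzylic C–O bond other than the two benzyl ethers, should give (3S,5S,6S)-1-(4-hydroxy-3-methoxyphenyl)-7-(4-hydroxyphenyl)heptane-3,5,6-triol F6. Oxidation with one equivalent of DDQ (THF, 0 °C) is then expected to form the quinone methide on the more electron-rich methoxylated ring A rather than ring B. O5 should close the six-membered ring in preference to O6, which would need a seven-membered ring, giving 20 directly.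

3. Step 7. Chelation may be incomplete and erode facial selectivity, the α-alkoxy aldehyde may epimerise on the Lewis acid, or the enol silane may be protodesilylated before it adds. The fallback sets out from 8 and returns at 14, replacing the aldol by an allylation, coupling and cleavage sequence. TiCl4-mediated, chelation-controlled Hosomi–Sakurai addition of commercial (2-bromoallyl)trimethylsilane to 8 (CH2Cl2, −78 °C) should give (4S,5S)-5-(benzyloxy)-6-[4-(benzyloxy)phenyl]-2-bromohex-1-en-4-ol F7. Commercial 2-methoxy-4-vinylphenol is silylated (TBSCl, imidazole) to tert-butyl(4-ethenyl-2-methoxyphenoxy)dimethylsilane F8. Hydroboration of F8 with 9-borabicyclo[3.3.1]nonane gives 9-{2-[4-(tert-butyldimethylsilyloxy)-3-methoxyphenyl]ethyl}-9-borabicyclo[3.3.1]nonane F9 in the flask. B-alkyl Suzuki–Miyaura coupling of F9 with F7 (PdCl2(dppf), Cs2CO3, DMF/THF/H2O) should give (4S,5S)-5-(benzyloxy)-6-[4-(benzyloxy)phenyl]-2-{2-[4-(tert-butyldimethylsilyloxy)-3-methoxyphenyl]ethyl}hex-1-en-4-ol F10. Lemieux–Johnson cleavage of the 1,1-disubstituted alkene (OsO4 cat., NaIO4, 2,6-lutidine, dioxane/H2O) then unmasks the C3 ketone and gives 14.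

**Further compounds**

F1 | step 10 | (E)-4-[4-(tert-butyldimethylsilyloxy)-3-methoxyphenyl]but-3-en-2-one | COc1cc(/C=C/C(C)=O)ccc1O[Si](C)(C)C(C)(C)C
F2 | step 10 | tert-butyl{2-methoxy-4-[(1E)-3-(trimethylsilyloxy)buta-1,3-dien-1-yl]phenoxy}dimethylsilane | COc1cc(/C=C/C(=C)O[Si](C)(C)C)ccc1O[Si](C)(C)C(C)(C)C
F3 | step 10 | (1E,5S,6S)-6-(benzyloxy)-7-[4-(benzyloxy)phenyl]-1-[4-(tert-butyldimethylsilyloxy)-3-methoxyphenyl]-5-hydroxyhept-1-en-3-one | COc1cc(/C=C/C(=O)C[C@H](O)[C@@H](OCc2ccccc2)Cc2ccc(OCc3ccccc3)cc2)ccc1O[Si](C)(C)C(C)(C)C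
F4 | step 10 | (1R,5S,6S)-6-(benzyloxy)-7-[4-(benzyloxy)phenyl]-1-[4-(tert-butyldimethylsilyloxy)-3-methoxyphenyl]-1,5-epoxyheptan-3-one | COc1cc([C@H]2CC(=O)C[C@@H]([C@@H](OCc3ccccc3)Cc3ccc(OCc4ccccc4)cc3)O2)ccc1O[Si](C)(C)C(C)(C)C
F5 | step 10 | (1R,3S,5S,6S)-6-(benzyloxy)-7-[4-(benzyloxy)phenyl]-1-[4-(tert-butyldimethylsilyloxy)-3-methoxyphenyl]-1,5-epoxyheptan-3-ol | COc1cc([C@H]2C[C@H](O)C[C@@H]([C@@H](OCc3ccccc3)Cc3ccc(OCc4ccccc4)cc3)O2)ccc1O[Si](C)(C)C(C)(C)C
F6 | step 11 | (3S,5S,6S)-1-(4-hydroxy-3-methoxyphenyl)-7-(4-hydroxyphenyl)heptane-3,5,6-triol | COc1cc(CC[C@H](O)C[C@H](O)[C@@H](O)Cc2ccc(O)cc2)ccc1O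
F7 | step 7 | (4S,5S)-5-(benzyloxy)-6-[4-(benzyloxy)phenyl]-2-bromohex-1-en-4-ol | C=C(Br)C[C@H](O)[C@@H](OCc1ccccc1)Cc1ccc(OCc2ccccc2)cc1
F8 | step 7 | tert-butyl(4-ethenyl-2-methoxyphenoxy)dimethylsilane | C=Cc1ccc(O[Si](C)(C)C(C)(C)C)c(OC)c1
F9 | step 7 | 9-{2-[4-(tert-butyldimethylsilyloxy)-3-methoxyphenyl]ethyl}-9-borabicyclo[3.3.1]nonane | COc1cc(CCB2C3CCCC2CCC3)ccc1O[Si](C)(C)C(C)(C)C
F10 | step 7 | (4S,5S)-5-(benzyloxy)-6-[4-(benzyloxy)phenyl]-2-{2-[4-(tert-butyldimethylsilyloxy)-3-methoxyphenyl]ethyl}hex-1-en-4-ol | COc1cc(CCC(=C)C[C@H](O)[C@@H](OCc2ccccc2)Cc2ccc(OCc3ccccc3)cc2)ccc1O[Si](C)(C)C(C)(C)C
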